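The seven-membered ring is read as an aromatic ring plus one carbon. C3a, C4, C5, C6, C7 and C8 (azulene numbering), with oxygen on C4 and C8 and methyl on C6, are the six ring carbons of 3,5-dimethoxytoluene; the quaternary C8a is a carbene carbon. An intramolecular Büchner reaction of an α-diazo ethyl ketone inserts C8a into the arene bond C3a–C8: it forms the C8–C8a bond, closes the cyclopentanone and expands the benzene ring to a cycloheptatriene in one operation, setting the angular methyl. The precursor is a flat 2,6-dimethoxy-4-methylphenyl carbinol bearing the isopropyl group and a diazoketone chain; hydroxyl-directed reductions then set the three secondary carbinols.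

Key step: step 5

Remark: positions are numbered as in azulene (C1 and C8 carry the acetoxy groups, C3 is the tertiary carbinol, C3a the ring-fusion CH, C4 the benzoate carbon, C6 the methyl-bearing alkene carbon, C8a the quaternary carbon). Diazoethane is taken as a freshly prepared ethereal solution (N-ethyl-N-nitrosourea, aqueous KOH).

Step 1
Reactants: 1 3,5-dimethoxytoluene; 2 N-methoxy-N-methyl-2-methylpropanamide
Product: 5 aryl ketone 1-(2,6-dimethoxy-4-methylphenyl)-2-methylpropan-1-one, via aryllithium 3 (not isolated), via lithium hemiaminal 4 (not isolated)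
Conditions: n-BuLi, TMEDA, THF, 0 °C to rt; then 2, −78 °C to rt; aq. HCl
Reagents that add atoms: N-methoxy-N-methyl-2-methylpropanamide, CC(C)C(=O)N(C)OC
Why: Directed ortho-lithiation should occur at the position flanked by both methoxy groups, and the aryllithium is acylated by the Weinreb amide, whose chelated tetrahedral adduct 4 collapses to the ketone only on work-up (Weinreb ketone synthesis; no stereocentre).

Step 2
Reactants: 5 aryl ketone; 6 allylboronic acid pinacol ester
Product: 8 homoallylic alcohol (3R)-3-(2,6-dimethoxy-4-methylphenyl)-2-methylhex-5-en-3-ol, via borate ester 7 (not isolated)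
Conditions: CuF2·2H2O (3 mol%), iPr-DuPHOS (6 mol%, antipode chosen for Si-face delivery), La(OiPr)3 (4.5 mol%), DMF, −40 °C; aq. work-up
Reagents that add atoms: allylboronic acid pinacol ester, C=CCB1OC(C)(C)C(C)(C)O1
Why: Copper-catalysed enantioselective allylboration of a ketone, in which a bisphosphine-bound allylcopper (regenerated from 6 by lanthanum-assisted transmetalation) adds through a six-membered transition state that distinguishes the twisted aryl group from isopropyl, so that Si-face delivery should set the (R)-carbinol that becomes C3.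

Step 3
Reactants: 8 homoallylic alcohol
Product: 9 hydroxy acid (3R)-3-(2,6-dimethoxy-4-methylphenyl)-3-hydroxy-4-methylpentanoic acid
Conditions: NaIO4, KMnO4 (cat.), K2CO3, t-BuOH–H2O, rt; work-up at pH 4, 0 °C
Reagents that add atoms: sodium periodate (oxygen source, relayed by catalytic permanganate), [Na+].[O-]I(=O)(=O)=O; water, O
Why: Lemieux–von Rudloff oxidation, in which catalytic permanganate dihydroxylates the terminal alkene and periodate cleaves the diol and re-oxidises manganese, should take the chain to the acid without touching the fully substituted carbinol centre or the methoxyarene in the buffered medium.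

Step 4
Reactants: 9 hydroxy acid; 10 N,O-bis(trimethylsilyl)acetamide; 11 diazoethane
Product: 14 diazoketone (5R)-2-diazo-5-(2,6-dimethoxy-4-methylphenyl)-6-methyl-5-[(trimethylsilyl)oxy]heptan-3-one, via bis-silyl derivative 12 (not isolated), via acid chloride 13 (not isolated)
Conditions: 10 (3 equiv), CH2Cl2, 40 °C, evaporate; (COCl)2, DMF (cat.), CH2Cl2, 0 °C; 11 (3 equiv), Et2O, −20 to 0 °C
Reagents that add atoms: N,O-bis(trimethylsilyl)acetamide, CC(=N[Si](C)(C)C)O[Si](C)(C)C; diazoethane, CC=[N+]=[N-]
Why: Persilylation masks the tertiary hydroxyl (which would otherwise insert into the carbenoid) and gives the silyl ester, which oxalyl chloride converts to the acid chloride under neutral conditions, and acylation of diazoethane (Arndt–Eistert-type diazoketone synthesis) should then give the α-diazo ethyl ketone with the stereocentre untouched.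

Step 5
Reactants: 14 diazoketone
Product: 16 azulenone (3R,8aS)-4,8-dimethoxy-6,8a-dimethyl-3-(propan-2-yl)-3-[(trimethylsilyl)oxy]-3,8a-dihydroazulen-1(2H)-one, via norcaradiene 15 (not isolated)
Conditions: Rh2(OAc)4 (1 mol%), CH2Cl2, reflux, slow addition of 14
Reagents that add atoms: none
Why: Rh2(OAc)4 should expel N2 from 14 to give a catalyst-bound electrophilic acyl(methyl)carbene that attacks the ipso carbon (future C3a, activated by two ortho methoxy groups) and the adjacent methoxy-bearing carbon (future C8), closing the cyclopentanone (5-exo attack on the arene π bond) and the cyclopropane of norcaradiene 15 (3-exo); disrotatory 6π electrocyclic opening then cleaves the old arene bond C3a–C8, so that the new C8–C8a bond completes the seven-membered ring. The closest known reaction type is the intramolecular Büchner reaction of 1-diazo-4-arylbutan-2-ones to 3,4-dihydroazulen-1-ones, including α-methyl diazoketones that give angular-methyl hydroazulenones. The only new stereocentre, C8a, is controlled by C3: in the closing conformation the smaller silyloxy group should eclipse the arene plane beside the non-reacting methoxy group while isopropyl points away from the carbenoid, placing the angular methyl cis to the oxygen and trans to isopropyl (8aS). The step needs arene addition to win over oxonium-ylide formation at the silyl ether, insertion into the isopropyl C–H bond and 1,2-hydride shift of the methyl carbenoid; the electron-rich symmetric arene (equivalent ortho positions, no regiochemical choice, no aromatic C–H to insert into) and the hindered silyl ether favour it, and the quaternary C8a blocks hydrogen shifts and rearomatisation of the cycloheptatriene.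

Step 6
Reactants: 16 azulenone
Product: 17 trione (3R,3aR,8aR)-3-hydroxy-6,8a-dimethyl-3-(propan-2-yl)-2,3,3a,5-tetrahydroazulene-1,4,8(8aH)-trione
Conditions: 0.5 M HCl, THF–H2O, 0 °C to rt
Reagents that add atoms: water, O
Why: Acid hydrolysis of the two enol ethers (C-protonation at C3a and C5, hydration of the oxocarbenium ions) and of the silyl ether should give the trione, with the alkene conjugated to the more electron-poor C8 carbonyl and with C3a (α to the C4 ketone) equilibrating to the trans ring fusion that keeps the C4 branch trans to isopropyl (3aR).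

Step 7
Reactants: 17 trione
Product: 18 triol enone (1S,3R,3aS,4S,8aR)-1,3,4-trihydroxy-6,8a-dimethyl-3-(propan-2-yl)-2,3,3a,4,5,8a-hexahydroazulen-8(1H)-one
Conditions: Me4NBH(OAc)3 (6 equiv), MeCN–AcOH (1:1), −35 °C
Reagents that add atoms: none
Why: Evans–Saksena reduction, in which the tertiary C3 hydroxyl exchanges onto boron and delivers hydride intramolecularly to the two saturated β-carbonyls C1 and C4 from its own face, should give the 1,3-anti carbinols (1S and 4S), while the hindered conjugated C8 ketone is expected to survive at low temperature.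

Step 8
Reactants: 18 triol enone
Product: 20 tetrol (1S,3R,3aS,4S,8R,8aR)-6,8a-dimethyl-3-(propan-2-yl)-1,2,3,3a,4,5,8,8a-octahydroazulene-1,3,4,8-tetrol, via diethylboron chelate 19 (not isolated)
Conditions: Et2BOMe (1.2 equiv), THF–MeOH (4:1), −78 °C; NaBH4; AcOH; MeOH co-evaporation
Reagents that add atoms: none
Why: Narasaka–Prasad reduction, in which the diethylboron chelate 19 between the C1 oxygen and the C8 carbonyl fixes a half-chair that external hydride attacks axially in 1,2-fashion, should give the syn-1,3-diol and hence the (8R)-allylic alcohol.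

Step 9
Reactants: 20 tetrol; 21 3,4-dimethoxybenzoyl chloride
Product: 24 diol ester (1S,3R,3aS,4S,8R,8aR)-1,3,8-trihydroxy-6,8a-dimethyl-3-(propan-2-yl)-1,2,3,3a,4,5,8,8a-octahydroazulen-4-yl 3,4-dimethoxybenzoate, via phenylboronate 22 (not isolated), via acylated phenylboronate 23 (not isolated)
Conditions: PhB(OH)2 (1.05 equiv), MgSO4, CH2Cl2, rt; pyridine, DMAP (cat.), 21, 0 °C to rt; pinacol, rt
Reagents that add atoms: 3,4-dimethoxybenzoyl chloride, COc1ccc(C(Cl)=O)cc1OC
Why: Transient boronate protection ties the syn-1,3-diol at C1 and C8 into a six-membered phenylboronate, so the only free secondary hydroxyl (C4) is acylated under DMAP catalysis while the tertiary C3 hydroxyl stays inert, and transesterification with pinacol should release the diol with no stereocentre affected.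

Step 10
Reactants: 24 diol ester; 25 acetic anhydride
Product: 26 target (1S,3R,3aS,4S,8R,8aR)-1,8-diacetoxy-3-hydroxy-6,8a-dimethyl-3-(propan-2-yl)-1,2,3,3a,4,5,8,8a-octahydroazulen-4-yl 3,4-dimethoxybenzoate
Conditions: Ac2O, Et3N, DMAP (cat.), CH2Cl2, rt
Reagents that add atoms: acetic anhydride, CC(=O)OC(C)=O
Why: DMAP-catalysed acetylation should esterify the two secondary alcohols at C1 and C8, whereas the hindered tertiary alcohol does not react at room temperature and no stereocentre changes.

Compound list
1 | 3,5-dimethoxytoluene | COc1cc(C)cc(OC)c1 | starting material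
2 | N-methoxy-N-methyl-2-methylpropanamide | CC(C)C(=O)N(C)OC | starting material
3 | (2,6-dimethoxy-4-methylphenyl)lithium | [Li]c1c(OC)cc(C)cc1OC | intermediate
4 | lithium 1-(2,6-dimethoxy-4-methylphenyl)-1-[methoxy(methyl)amino]-2-methylpropan-1-olate | CC(C)C(O[Li])(N(C)OC)c1c(OC)cc(C)cc1OC | intermediate
5 | 1-(2,6-dimethoxy-4-methylphenyl)-2-methylpropan-1-one | CC(C)C(=O)c1c(OC)cc(C)cc1OC | intermediate
6 | allylboronic acid pinacol ester (2-allyl-4,4,5,5-tetramethyl-1,3,2-dioxaborolane) | C=CCB1OC(C)(C)C(C)(C)O1 | starting material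
7 | 2-{[(3R)-3-(2,6-dimethoxy-4-methylphenyl)-2-methylhex-5-en-3-yl]oxy}-4,4,5,5-tetramethyl-1,3,2-dioxaborolane | C=CC[C@@](OB1OC(C)(C)C(C)(C)O1)(C(C)C)c1c(OC)cc(C)cc1OC | intermediate
8 | (3R)-3-(2,6-dimethoxy-4-methylphenyl)-2-methylhex-5-en-3-ol | C=CC[C@@](O)(C(C)C)c1c(OC)cc(C)cc1OC | intermediate
9 | (3R)-3-(2,6-dimethoxy-4-methylphenyl)-3-hydroxy-4-methylpentanoic acid | OC(=O)C[C@@](O)(C(C)C)c1c(OC)cc(C)cc1OC | intermediate
10 | N,O-bis(trimethylsilyl)acetamide | CC(=N[Si](C)(C)C)O[Si](C)(C)C | starting material
11 | diazoethane (freshly prepared reagent) | CC=[N+]=[N-] | starting material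
12 | trimethylsilyl (3R)-3-(2,6-dimethoxy-4-methylphenyl)-4-methyl-3-[(trimethylsilyl)oxy]pentanoate | C[Si](C)(C)OC(=O)C[C@@](O[Si](C)(C)C)(C(C)C)c1c(OC)cc(C)cc1OC | intermediate
13 | (3R)-3-(2,6-dimethoxy-4-methylphenyl)-4-methyl-3-[(trimethylsilyl)oxy]pentanoyl chloride | ClC(=O)C[C@@](O[Si](C)(C)C)(C(C)C)c1c(OC)cc(C)cc1OC | intermediate
14 | (5R)-2-diazo-5-(2,6-dimethoxy-4-methylphenyl)-6-methyl-5-[(trimethylsilyl)oxy]heptan-3-one | CC(=[N+]=[N-])C(=O)C[C@@](O[Si](C)(C)C)(C(C)C)c1c(OC)cc(C)cc1OC | intermediate
15 | norcaradiene valence isomer of 16 (cyclopropane of C8a, C3a and C8 fused to the cyclopentanone and to a methoxy-substituted cyclohexadiene; angular methyl over the diene) | C[C@]12C(=O)C[C@@](O[Si](C)(C)C)(C(C)C)[C@]13C(OC)=CC(C)=C[C@]23OC | intermediate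
16 | (3R,8aS)-4,8-dimethoxy-6,8a-dimethyl-3-(propan-2-yl)-3-[(trimethylsilyl)oxy]-3,8a-dihydroazulen-1(2H)-one | C[C@]12C(=O)C[C@@](O[Si](C)(C)C)(C(C)C)C1=C(OC)C=C(C)C=C2OC | intermediate
17 | (3R,3aR,8aR)-3-hydroxy-6,8a-dimethyl-3-(propan-2-yl)-2,3,3a,5-tetrahydroazulene-1,4,8(8aH)-trione | C[C@]12C(=O)C[C@@](O)(C(C)C)[C@@H]1C(=O)CC(C)=CC2=O | intermediate
18 | (1S,3R,3aS,4S,8aR)-1,3,4-trihydroxy-6,8a-dimethyl-3-(propan-2-yl)-2,3,3a,4,5,8a-hexahydroazulen-8(1H)-one | O[C@H]1CC(C)=CC(=O)[C@@]2(C)[C@@H](O)C[C@@](O)(C(C)C)[C@H]12 | intermediate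
19 | 1-O-diethylboryl derivative of 18 (boron also coordinated by the C8 carbonyl oxygen) | O[C@H]1CC(C)=CC(=O)[C@@]2(C)[C@@H](OB(CC)CC)C[C@@](O)(C(C)C)[C@H]12 | intermediate
20 | (1S,3R,3aS,4S,8R,8aR)-6,8a-dimethyl-3-(propan-2-yl)-1,2,3,3a,4,5,8,8a-octahydroazulene-1,3,4,8-tetrol | O[C@H]1CC(C)=C[C@@H](O)[C@@]2(C)[C@@H](O)C[C@@](O)(C(C)C)[C@H]12 | intermediate
21 | 3,4-dimethoxybenzoyl chloride | COc1ccc(C(Cl)=O)cc1OC | starting material
22 | cyclic phenylboronate of 20 across the C1 and C8 oxygens | O[C@H]1CC(C)=C[C@@H](O3)[C@@]2(C)[C@@H](OB3c4ccccc4)C[C@@](O)(C(C)C)[C@H]12 | intermediate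
23 | 4-O-(3,4-dimethoxybenzoyl) derivative of 22 | COc1ccc(C(=O)O[C@H]2CC(C)=C[C@@H](O4)[C@@]3(C)[C@@H](OB4c5ccccc5)C[C@@](O)(C(C)C)[C@H]23)cc1OC | intermediate
24 | (1S,3R,3aS,4S,8R,8aR)-1,3,8-trihydroxy-6,8a-dimethyl-3-(propan-2-yl)-1,2,3,3a,4,5,8,8a-octahydroazulen-4-yl 3,4-dimethoxybenzoate | COc1ccc(C(=O)O[C@H]2CC(C)=C[C@@H](O)[C@@]3(C)[C@@H](O)C[C@@](O)(C(C)C)[C@H]23)cc1OC | intermediate
25 | acetic anhydride | CC(=O)OC(C)=O | starting material
26 | (1S,3R,3aS,4S,8R,8aR)-1,8-diacetoxy-3-hydroxy-6,8a-dimethyl-3-(propan-2-yl)-1,2,3,3a,4,5,8,8a-octahydroazulen-4-yl 3,4-dimethoxybenzoate | COc1ccc(C(=O)O[C@H]2CC(C)=C[C@@H](OC(C)=O)[C@@]3(C)[C@@H](OC(C)=O)C[C@@](O)(C(C)C)[C@H]23)cc1OC | target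

Total step count: 10. Longest linear sequence: 10 steps (from 1 to 26).

Steps most likely to fail

Step 5 (key step). The methyl-substituted carbenoid may be lost to 1,2-hydride shift, be intercepted by the silyl ether oxygen (oxonium ylide), insert into the isopropyl C–H bond, or add with the wrong facial sense.

Step 2. The di-ortho-substituted aryl isopropyl ketone may react too slowly or with poor enantiofacial discrimination. The fallback makes the carbinol racemic and resolves it. It sets out from ketone 5: a Reformatsky reaction (ethyl bromoacetate, Zn, THF) should give racemic ethyl 3-(2,6-dimethoxy-4-methylphenyl)-3-hydroxy-4-methylpentanoate F1, and LiOH gives the racemic acid 3-(2,6-dimethoxy-4-methylphenyl)-3-hydroxy-4-methylpentanoic acid F2. Crystallisation with 1-phenylethylamine should separate the 1-phenylethylammonium salt of the (R)-acid F3 (the enantiomer of the amine is chosen so that this salt is the less soluble one). Mild acidification releases acid 9, where the route is rejoined.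

Step 7. Chemoselectivity may be lost: once the C1 hydroxyl has formed it can deliver hydride to the C8 enone, giving the anti (8S) carbinol. The fallback replaces chemoselective reduction by exhaustive reduction and selective re-oxidation. It sets out from trione 17, which is reduced completely with excess Me4NBH(OAc)3 to the 8-epi-tetrol (1S,3R,3aS,4S,8S,8aR)-6,8a-dimethyl-3-(propan-2-yl)-1,2,3,3a,4,5,8,8a-octahydroazulene-1,3,4,8-tetrol F4. MnO2 in CH2Cl2 should then oxidise only the allylic C8 alcohol and come back to the route at enone 18.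

Further compounds
F1 | step 2 | racemic ethyl 3-(2,6-dimethoxy-4-methylphenyl)-3-hydroxy-4-methylpentanoate | CCOC(=O)CC(O)(C(C)C)c1c(OC)cc(C)cc1OC
F2 | step 2 | racemic 3-(2,6-dimethoxy-4-methylphenyl)-3-hydroxy-4-methylpentanoic acid | OC(=O)CC(O)(C(C)C)c1c(OC)cc(C)cc1OC
F3 | step 2 | 1-phenylethylammonium (3R)-3-(2,6-dimethoxy-4-methylphenyl)-3-hydroxy-4-methylpentanoate (the structure does not show the hand of the amine) | CC([NH3+])c1ccccc1.[O-]C(=O)C[C@@](O)(C(C)C)c1c(OC)cc(C)cc1OC
F4 | step 7 | (1S,3R,3aS,4S,8S,8aR)-6,8a-dimethyl-3-(propan-2-yl)-1,2,3,3a,4,5,8,8a-octahydroazulene-1,3,4,8-tetrol | O[C@H]1CC(C)=C[C@H](O)[C@@]2(C)[C@@H](O)C[C@@](O)(C(C)C)[C@H]12
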